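**Plan**
Retrosynthesis (labdane numbering): the C6 acetate, the enol ether C14=C15, the epoxide C8–C17 and the spiro ether (O–C13, then C9–C11) are removed to reach a tricyclic 9-ketone. Then C3–C4 and C4–CH3 are cut (lactone α-alkylations), and last C5–C10 and O–C20 together.
Enabling feature: the δ-lactone ring O–C20–C10–C5–C4–C19 is a masked dihydropyran, the cycloadduct of the 1-oxadiene O=C19–C4=C5 with the alkene C10=C20; the four carbons C6–C9 of ring B tether the two.
Forward: (R)-5-(hydroxymethyl)butyrolactone (C5–C9) plus a vinyl unit (C10, C20, C1–C3) gives an aldehyde. Knoevenagel/hetero-Diels–Alder with Meldrum's acid closes ring B and the lactone ring at once, and a bridging alkylation closes ring A.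
Then: C9 ketone, 8(17)-enone, furylethyl addition, butenolide, spiro tetrahydrofuran, epoxide, dihydrofuran, acetate.
Stereochemistry: C6 from the chiral pool; C5 and C10 from the cycloaddition (trans ring B/lactone junction, which is the H5-cis-to-C20, cis-fused A/B arrangement of the given SMILES); C4 forced by the bicyclo[3.3.1] closure; C9 and C8 by attack anti to C1; C13 by a reversible oxa-Michael addition with recycling.

Key step: step 8

Remark: locants follow labdane numbering throughout (C19 lactone carbonyl, C20 lactone CH2, C17 epoxide CH2, C15/C16 dihydrofuran CH/CH2); compounds 1, 4, 12 and 23 are taken as commercial.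

Step 1
Reactants: 1 5-chloropent-1-yne
Product: 3 2-bromo-5-chloropent-1-ene, via (Z)-bromoalkenyl-9-BBN adduct 2 (not isolated)
Conditions: B-Br-9-BBN, CH2Cl2, 0 °C; then AcOH, 0 °C to rt
Reagents that add atoms: B-bromo-9-borabicyclo[3.3.1]nonane, BrB1C2CCCC1CCC2
Why: Bromoboration adds B–Br syn across the terminal alkyne with bromine on the internal carbon, and protonolysis of the C–B bond leaves the 2-bromo-1-alkene while the alkyl chloride is inert.

Step 2
Reactants: 4 (R)-5-(hydroxymethyl)dihydrofuran-2(3H)-one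
Product: 5 (4R)-4,5-dihydroxy-N-methoxy-N-methylpentanamide
Conditions: MeNH(OMe)·HCl, i-PrMgCl, THF, −20 to 0 °C; crude product carried on at once
Reagents that add atoms: N,O-dimethylhydroxylamine hydrochloride, CNOC.Cl
Why: Weinreb aminolysis opens the γ-lactone at the acyl carbon only, so the carbinol centre (future C6) keeps its configuration.

Step 3
Reactants: 5 (4R)-4,5-dihydroxy-N-methoxy-N-methylpentanamide
Product: 6 (4R)-4,5-bis(tert-butyldimethylsilyloxy)-N-methoxy-N-methylpentanamide
Conditions: TBSCl (2.5 equiv), imidazole, DMF, rt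
Reagents that add atoms: tert-butyldimethylsilyl chloride, CC(C)(C)[Si](C)(C)Cl
Why: Imidazole-mediated silylation of both hydroxyls stops relactonisation and installs the C6 protecting group that is carried to the end.

Step 4
Reactants: 6 (4R)-4,5-bis(tert-butyldimethylsilyloxy)-N-methoxy-N-methylpentanamide; 3 2-bromo-5-chloropent-1-ene
Product: 8 (2R)-1,2-bis(tert-butyldimethylsilyloxy)-9-chloro-6-methylidenenonan-5-one, via (5-chloropent-1-en-2-yl)lithium 7 (not isolated)
Conditions: 3, t-BuLi (2 equiv), Et2O, −78 °C; then 6, −78 °C; cold aq. NH4Cl quench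
Reagents that add atoms: none
Why: Bromine–lithium exchange followed by a Weinreb ketone synthesis gives the α-methylene ketone by single addition through the chelated tetrahedral intermediate, and the primary chloride does not react at −78 °C.

Step 5
Reactants: 8 (2R)-1,2-bis(tert-butyldimethylsilyloxy)-9-chloro-6-methylidenenonan-5-one
Product: 9 2-[(3R)-3,4-bis(tert-butyldimethylsilyloxy)butyl]-2-(5-chloropent-1-en-2-yl)-1,3-dioxolane
Conditions: TMSOCH2CH2OTMS, TMSOTf (cat.), CH2Cl2, −78 to −20 °C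
Reagents that add atoms: 1,2-bis(trimethylsilyloxy)ethane, C[Si](C)(C)OCCO[Si](C)(C)C
Why: Aprotic silyl-triflate-catalysed ketalisation protects the enone carbonyl (C9) without moving the double bond and turns the electron-poor enone alkene into the isolated 1,1-disubstituted alkene needed as dienophile.

Step 6
Reactants: 9 2-[(3R)-3,4-bis(tert-butyldimethylsilyloxy)butyl]-2-(5-chloropent-1-en-2-yl)-1,3-dioxolane
Product: 10 (2R)-2-(tert-butyldimethylsilyloxy)-4-[2-(5-chloropent-1-en-2-yl)-1,3-dioxolan-2-yl]butan-1-ol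
Conditions: HF·pyridine, pyridine, THF, 0 °C
Reagents that add atoms: none
Why: Buffered fluoride cleaves the unhindered primary silyl ether much faster than the secondary one (steric differentiation) and leaves the dioxolane untouched.

Step 7
Reactants: 10 (2R)-2-(tert-butyldimethylsilyloxy)-4-[2-(5-chloropent-1-en-2-yl)-1,3-dioxolan-2-yl]butan-1-ol
Product: 11 (2R)-2-(tert-butyldimethylsilyloxy)-4-[2-(5-chloropent-1-en-2-yl)-1,3-dioxolan-2-yl]butanal
Conditions: Dess–Martin periodinane, NaHCO3, CH2Cl2, 0 °C to rt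
Reagents that add atoms: none
Why: Buffered Dess–Martin oxidation should give the α-silyloxy aldehyde without epimerising C6.

Step 8
Reactants: 11 (2R)-2-(tert-butyldimethylsilyloxy)-4-[2-(5-chloropent-1-en-2-yl)-1,3-dioxolan-2-yl]butanal; 12 Meldrum's acid
Product: 14 (5S,6R,10S)-cycloadduct: ring B (6-OTBS; 9,9-ethylenedioxy; 10-(3-chloropropyl)) trans-fused at C5–C10 to a 2,2-dimethylpyrano[2,3-d][1,3]dioxin-4-one, via alkylidene Meldrum's acid 13 (not isolated)
Conditions: 12, EDDA (cat.), 4 Å MS, MeCN, rt; then toluene, 80–110 °C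
Reagents that add atoms: none
Why: Amine-salt-catalysed Knoevenagel condensation gives the 1-oxa-1,3-diene 13 (O=C19–C4=C5), which adds intramolecularly to the C10=C20 alkene in an inverse-electron-demand hetero-Diels–Alder reaction that forms C5–C10 and O–C20 in one concerted, asynchronous [4+2] event. The closest known reaction type is the domino Knoevenagel/hetero-Diels–Alder reaction of aliphatic aldehydes of the citronellal type that carry an unactivated alkene. Ring B closes in the fused mode through the four-atom tether C6–C9 (six-membered carbocycle, exo with respect to the alkene, bond to its inner carbon), and the dihydropyran that becomes the lactone ring closes in the same event by O-attack on the terminal CH2. C5 is controlled by C6: the C6–H bond eclipses the alkylidene to avoid allylic 1,3-strain, the silyloxy group sits equatorial and the alkene adds anti to it; C10 is set by the exo chair transition state typical of aliphatic tethers, which gives the trans ring B/pyran junction with the chloropropyl chain axial. The step needs fused over bridged regiochemistry and exo over endo selectivity, and the short tether (six- versus seven-membered carbocycle), the Thorpe–Ingold effect of the C9 dioxolane and the chair-like tether should secure both.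

Step 9
Reactants: 14 (5S,6R,10S)-cycloadduct
Product: 16 (5R,6R,10S)-bicyclic δ-lactone: ring B (6-OTBS; 9,9-ethylenedioxy; 10-(3-chloropropyl)) trans-fused to the C19–O–C20 lactone ring with C4H2, via malonic half-acid lactone 15 (not isolated)
Conditions: H2O, 2,6-lutidine, 1,4-dioxane, 100 °C
Reagents that add atoms: none
Why: Thermal loss of acetone from the 1,3-dioxin-4-one in wet solvent and decarboxylation of the resulting malonic half-acid give the δ-lactone without touching a stereocentre, while the hindered base keeps the medium neutral for the ketal and does not alkylate on the chloride.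

Step 10
Reactants: 16 (5R,6R,10S)-bicyclic δ-lactone
Product: 17 (5R,6R,10S)-4-methyl δ-lactone (mixture of C4 epimers)
Conditions: LDA, THF, −78 °C; MeI, −78 to −40 °C
Reagents that add atoms: iodomethane, CI
Why: Kinetic deprotonation at C4 and C-methylation (lactone enolate alkylation) introduce C18; the C4 configuration is irrelevant because C4 becomes planar again in step 12.

Step 11
Reactants: 17 (5R,6R,10S)-4-methyl δ-lactone
Product: 18 (5R,6R,10S)-4-methyl-10-(3-iodopropyl) δ-lactone (mixture of C4 epimers)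
Conditions: NaI, acetone, reflux
Reagents that add atoms: sodium iodide, [Na+].[I-]
Why: Finkelstein exchange turns the unhindered primary chloride into the iodide needed for ring closure at low temperature.

Step 12
Reactants: 18 (5R,6R,10S)-4-methyl-10-(3-iodopropyl) δ-lactone
Product: 19 (4S,5S,6R,10S)-6-(tert-butyldimethylsilyloxy)-9,9-ethylenedioxy-11,12,13,14,15,16,17-heptanorlabdan-19,20-olide
Conditions: KHMDS, THF, −78 to 0 °C
Reagents that add atoms: none
Why: Intramolecular enolate alkylation in the 6-(enolendo)-exo-tet mode closes ring A; the iodopropyl chain is axial on C10 and can reach C4 from one face only, so the bicyclo[3.3.1] closure fixes the quaternary centre C4.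

Step 13
Reactants: 19 (4S,5S,6R,10S)-6-(tert-butyldimethylsilyloxy)-9,9-ethylenedioxy-11,12,13,14,15,16,17-heptanorlabdan-19,20-olide
Product: 20 (4S,5S,6R,10S)-6-(tert-butyldimethylsilyloxy)-9-oxo-11,12,13,14,15,16,17-heptanorlabdan-19,20-olide
Conditions: PPTS (cat.), acetone/H2O, 60 °C
Reagents that add atoms: water, O
Why: Mild acid-catalysed ketal hydrolysis should free the C9 ketone while the secondary silyl ether and the hindered lactone survive.

Step 14
Reactants: 20 (4S,5S,6R,10S)-6-(tert-butyldimethylsilyloxy)-9-oxo-11,12,13,14,15,16,17-heptanorlabdan-19,20-olide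
Product: 22 (4S,5S,6R,10S)-6-(tert-butyldimethylsilyloxy)-9-oxo-11,12,13,14,15,16-hexanorlabd-8(17)-en-19,20-olide, via C8 Mannich base 21 (not isolated)
Conditions: (CH2O)n, PhNHMe·CF3CO2H, THF, reflux
Reagents that add atoms: paraformaldehyde (as formaldehyde), C=O
Why: Mannich condensation and elimination of the amine (direct α-methylenation) can take place only at C8 because C10 is quaternary.

Step 15
Reactants: 23 2-(furan-3-yl)ethanol
Product: 24 3-(2-iodoethyl)furan
Conditions: I2, PPh3, imidazole, CH2Cl2, 0 °C to rt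
Reagents that add atoms: iodine, II
Why: Appel-type iodination of the primary alcohol gives the side-chain iodide.

Step 16
Reactants: 22 (4S,5S,6R,10S)-6-(tert-butyldimethylsilyloxy)-9-oxo-11,12,13,14,15,16-hexanorlabd-8(17)-en-19,20-olide; 24 3-(2-iodoethyl)furan
Product: 26 (4S,5S,6R,9R,10S)-6-(tert-butyldimethylsilyloxy)-15,16-epoxy-9-hydroxylabda-8(17),13(16),14-trien-19,20-olide, via [2-(furan-3-yl)ethyl]lithium 25 (not isolated)
Conditions: 24, t-BuLi (2 equiv), Et2O, −78 °C; CeCl3, THF, −78 °C; then 22, −78 °C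
Reagents that add atoms: none
Why: Iodine–lithium exchange and transmetalation to cerium give a weakly basic reagent that adds 1,2 to the hindered enone carbonyl and not to the lactone, entering axially on the face anti to the axial C1 of ring A (convex face of the cis-fused decalin), which places C11 cis to H5 and the hydroxyl equatorial.

Step 17
Reactants: 26 (4S,5S,6R,9R,10S)-6-(tert-butyldimethylsilyloxy)-15,16-epoxy-9-hydroxylabda-8(17),13(16),14-trien-19,20-olide
Product: 28 (4S,5S,6R,9R,10S)-6-(tert-butyldimethylsilyloxy)-9-hydroxylabda-8(17),13-diene-15,16:19,20-diolide, via 16-hydroxybutenolide 27 (not isolated)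
Conditions: O2, hν, tetraphenylporphyrin (cat.), i-Pr2NEt, CH2Cl2, −78 °C; then NaBH4, EtOH, 0 °C; aq. HCl to pH 3
Reagents that add atoms: oxygen, O=O
Why: Singlet-oxygen [4+2] addition to the furan and hindered-base fragmentation at the unhindered C15–H give the β-substituted γ-hydroxybutenolide, whose masked C16 aldehyde is reduced by borohydride and relactonises; the furan reacts far faster than the 1,1-disubstituted alkene.

Step 18
Reactants: 28 (4S,5S,6R,9R,10S)-6-(tert-butyldimethylsilyloxy)-9-hydroxylabda-8(17),13-diene-15,16:19,20-diolide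
Product: 29 (4S,5S,6R,9R,10S,13R)-6-(tert-butyldimethylsilyloxy)-9,13-epoxylabd-8(17)-ene-15,16:19,20-diolide
Conditions: t-BuOK (cat.), THF, 0 °C to rt
Reagents that add atoms: none
Why: Intramolecular oxa-Michael addition (5-exo-trig) of the C9 alkoxide to C13 of the butenolide closes the spiro tetrahydrofuran; substrate control at C13 is weak and both C13 epimers are expected, but the addition is reversible, so the separated 13S epimer can be returned to the same conditions and funnelled into 29.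

Step 19
Reactants: 29 (4S,5S,6R,9R,10S,13R)-6-(tert-butyldimethylsilyloxy)-9,13-epoxylabd-8(17)-ene-15,16:19,20-diolide
Product: 30 (4S,5S,6R,8R,9S,10S,13R)-6-(tert-butyldimethylsilyloxy)-8,17:9,13-diepoxylabdane-15,16:19,20-diolide
Conditions: mCPBA, NaHCO3, CH2Cl2, 0 °C
Reagents that add atoms: 3-chloroperoxybenzoic acid, OOC(=O)c1cccc(Cl)c1
Why: Prilezhaev epoxidation of the only alkene should deliver oxygen from the face anti to the axial C1 (cis to C11), because the other face is shielded by ring A and the etherified C9 oxygen can no longer direct the peracid.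

Step 20
Reactants: 30 (4S,5S,6R,8R,9S,10S,13R)-6-(tert-butyldimethylsilyloxy)-8,17:9,13-diepoxylabdane-15,16:19,20-diolide
Product: 31 (4S,5S,6R,8R,9S,10S,13R)-6-(tert-butyldimethylsilyloxy)-15-hydroxy-8,17:9,13:15,16-triepoxylabdan-19,20-olide (C15 anomers)
Conditions: DIBAL-H (1.2 equiv), CH2Cl2, −78 °C; Rochelle salt work-up
Reagents that add atoms: none
Why: At −78 °C the hydride reduces the unhindered γ-lactone to the lactol faster than the δ-lactone whose carbonyl is flanked by quaternary C4 (steric chemoselectivity) and leaves the epoxide intact.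

Step 21
Reactants: 31 15-lactol
Product: 33 (4S,5S,6R,8R,9S,10S,13R)-6-(tert-butyldimethylsilyloxy)-8,17:9,13:15,16-triepoxylabd-14-en-19,20-olide, via lactol 15-mesylate 32 (not isolated)
Conditions: MsCl, Et3N, CH2Cl2, −20 °C to rt
Reagents that add atoms: none
Why: Sulfonylation of the anomeric hydroxyl and base-induced elimination (only C14 carries β-hydrogens) give the 2,3-dihydrofuran under non-acidic conditions.

Step 22
Reactants: 33 6-O-TBS enol ether
Product: 34 (4S,5S,6R,8R,9S,10S,13R)-6-hydroxy-8,17:9,13:15,16-triepoxylabd-14-en-19,20-olide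
Conditions: TBAF, THF, 0 °C to rt
Reagents that add atoms: none
Why: Fluoride cleaves the silyl ether without acid, so the epoxide, the enol ether and the lactone should survive.

Step 23
Reactants: 34 6-alcohol
Product: 35 target: (4S,5S,6R,8R,9S,10S,13R)-6-acetoxy-8,17:9,13:15,16-triepoxylabd-14-en-19,20-olide
Conditions: Ac2O, pyridine, DMAP (cat.), CH2Cl2, rt
Reagents that add atoms: acetic anhydride, CC(=O)OC(C)=O
Why: Nucleophile-catalysed acetylation of the equatorial secondary C6 alcohol under basic conditions gives the target.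

**Compound list**
1 | 5-chloropent-1-yne | C#CCCCCl | starting material
2 | (Z)-B-(2-bromo-5-chloropent-1-en-1-yl)-9-borabicyclo[3.3.1]nonane | ClCCC/C(Br)=C/B1C2CCCC1CCC2 | intermediate (not isolated)
3 | 2-bromo-5-chloropent-1-ene | C=C(Br)CCCCl | intermediate
4 | (R)-5-(hydroxymethyl)dihydrofuran-2(3H)-one | OC[C@H]1CCC(=O)O1 | starting material
5 | (4R)-4,5-dihydroxy-N-methoxy-N-methylpentanamide | OC[C@H](O)CCC(=O)N(C)OC | intermediate
6 | (4R)-4,5-bis(tert-butyldimethylsilyloxy)-N-methoxy-N-methylpentanamide | CC(C)(C)[Si](C)(C)OC[C@H](O[Si](C)(C)C(C)(C)C)CCC(=O)N(C)OC | intermediate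
7 | (5-chloropent-1-en-2-yl)lithium | [Li]C(=C)CCCCl | intermediate (not isolated)
8 | (2R)-1,2-bis(tert-butyldimethylsilyloxy)-9-chloro-6-methylidenenonan-5-one | CC(C)(C)[Si](C)(C)OC[C@H](O[Si](C)(C)C(C)(C)C)CCC(=O)C(=C)CCCCl | intermediate
9 | 2-[(3R)-3,4-bis(tert-butyldimethylsilyloxy)butyl]-2-(5-chloropent-1-en-2-yl)-1,3-dioxolane | CC(C)(C)[Si](C)(C)OC[C@H](O[Si](C)(C)C(C)(C)C)CCC1(OCCO1)C(=C)CCCCl | intermediate
10 | (2R)-2-(tert-butyldimethylsilyloxy)-4-[2-(5-chloropent-1-en-2-yl)-1,3-dioxolan-2-yl]butan-1-ol | OC[C@H](O[Si](C)(C)C(C)(C)C)CCC1(OCCO1)C(=C)CCCCl | intermediate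
11 | (2R)-2-(tert-butyldimethylsilyloxy)-4-[2-(5-chloropent-1-en-2-yl)-1,3-dioxolan-2-yl]butanal | O=C[C@H](O[Si](C)(C)C(C)(C)C)CCC1(OCCO1)C(=C)CCCCl | intermediate
12 | Meldrum's acid (2,2-dimethyl-1,3-dioxane-4,6-dione) | CC1(C)OC(=O)CC(=O)O1 | starting material
13 | 5-{(2R)-2-(tert-butyldimethylsilyloxy)-4-[2-(5-chloropent-1-en-2-yl)-1,3-dioxolan-2-yl]butylidene}-2,2-dimethyl-1,3-dioxane-4,6-dione | CC1(C)OC(=O)C(=C[C@H](O[Si](C)(C)C(C)(C)C)CCC2(OCCO2)C(=C)CCCCl)C(=O)O1 | intermediate (not isolated)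
14 | (5S,6R,10S)-cycloadduct: ring B (6-OTBS; 9,9-ethylenedioxy; 10-(3-chloropropyl)) trans-fused at C5–C10 to a 2,2-dimethylpyrano[2,3-d][1,3]dioxin-4-one | CC(C)(C)[Si](C)(C)O[C@@H]1CCC2(OCCO2)[C@]3(CCCCl)COC4=C(C(=O)OC(C)(C)O4)[C@@H]13 | intermediate
15 | (5R,6R,10S)-δ-lactone 4-carboxylic acid (malonic half-acid, C4 epimers) | CC(C)(C)[Si](C)(C)O[C@@H]1CCC2(OCCO2)[C@]3(CCCCl)COC(=O)C(C(=O)O)[C@@H]13 | intermediate (not isolated)
16 | (5R,6R,10S)-bicyclic δ-lactone (6-OTBS; 9,9-ethylenedioxy; 10-(3-chloropropyl); C4H2) | CC(C)(C)[Si](C)(C)O[C@@H]1CCC2(OCCO2)[C@]3(CCCCl)COC(=O)C[C@@H]13 | intermediate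
17 | (5R,6R,10S)-4-methyl δ-lactone (C4 epimers) | CC(C)(C)[Si](C)(C)O[C@@H]1CCC2(OCCO2)[C@]3(CCCCl)COC(=O)C(C)[C@@H]13 | intermediate
18 | (5R,6R,10S)-4-methyl-10-(3-iodopropyl) δ-lactone (C4 epimers) | CC(C)(C)[Si](C)(C)O[C@@H]1CCC2(OCCO2)[C@]3(CCCI)COC(=O)C(C)[C@@H]13 | intermediate
19 | (4S,5S,6R,10S)-6-(tert-butyldimethylsilyloxy)-9,9-ethylenedioxy-11,12,13,14,15,16,17-heptanorlabdan-19,20-olide | CC(C)(C)[Si](C)(C)O[C@@H]1CCC2(OCCO2)[C@]23CCC[C@](C)(C(=O)OC2)[C@@H]13 | intermediate
20 | (4S,5S,6R,10S)-6-(tert-butyldimethylsilyloxy)-9-oxo-11,12,13,14,15,16,17-heptanorlabdan-19,20-olide | CC(C)(C)[Si](C)(C)O[C@@H]1CCC(=O)[C@]23CCC[C@](C)(C(=O)OC2)[C@@H]13 | intermediate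
21 | C8 Mannich base: 8-[(N-methylanilino)methyl] derivative of 20 (C8 epimers) | CC(C)(C)[Si](C)(C)O[C@@H]1CC(CN(C)c2ccccc2)C(=O)[C@]23CCC[C@](C)(C(=O)OC2)[C@@H]13 | intermediate (not isolated)
22 | (4S,5S,6R,10S)-6-(tert-butyldimethylsilyloxy)-9-oxo-11,12,13,14,15,16-hexanorlabd-8(17)-en-19,20-olide | CC(C)(C)[Si](C)(C)O[C@@H]1CC(=C)C(=O)[C@]23CCC[C@](C)(C(=O)OC2)[C@@H]13 | intermediate
23 | 2-(furan-3-yl)ethanol | OCCc1ccoc1 | starting material
24 | 3-(2-iodoethyl)furan | ICCc1ccoc1 | intermediate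
25 | [2-(furan-3-yl)ethyl]lithium | [Li]CCc1ccoc1 | intermediate (not isolated)
26 | (4S,5S,6R,9R,10S)-6-(tert-butyldimethylsilyloxy)-15,16-epoxy-9-hydroxylabda-8(17),13(16),14-trien-19,20-olide | CC(C)(C)[Si](C)(C)O[C@@H]1CC(=C)[C@](O)(CCc2ccoc2)[C@]23CCC[C@](C)(C(=O)OC2)[C@@H]13 | intermediate
27 | (4S,5S,6R,9R,10S)-6-(tert-butyldimethylsilyloxy)-9,16-dihydroxylabda-8(17),13-diene-15,16:19,20-diolide (C16 epimers) | CC(C)(C)[Si](C)(C)O[C@@H]1CC(=C)[C@](O)(CCC2=CC(=O)OC2O)[C@]23CCC[C@](C)(C(=O)OC2)[C@@H]13 | intermediate (not isolated)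
28 | (4S,5S,6R,9R,10S)-6-(tert-butyldimethylsilyloxy)-9-hydroxylabda-8(17),13-diene-15,16:19,20-diolide | CC(C)(C)[Si](C)(C)O[C@@H]1CC(=C)[C@](O)(CCC2=CC(=O)OC2)[C@]23CCC[C@](C)(C(=O)OC2)[C@@H]13 | intermediate
29 | (4S,5S,6R,9R,10S,13R)-6-(tert-butyldimethylsilyloxy)-9,13-epoxylabd-8(17)-ene-15,16:19,20-diolide | CC(C)(C)[Si](C)(C)O[C@@H]1CC(=C)[C@]2(CC[C@]3(CC(=O)OC3)O2)[C@]23CCC[C@](C)(C(=O)OC2)[C@@H]13 | intermediate
30 | (4S,5S,6R,8R,9S,10S,13R)-6-(tert-butyldimethylsilyloxy)-8,17:9,13-diepoxylabdane-15,16:19,20-diolide | CC(C)(C)[Si](C)(C)O[C@@H]1C[C@@]2(CO2)[C@]2(CC[C@]3(CC(=O)OC3)O2)[C@]23CCC[C@](C)(C(=O)OC2)[C@@H]13 | intermediate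
31 | (4S,5S,6R,8R,9S,10S,13R)-6-(tert-butyldimethylsilyloxy)-15-hydroxy-8,17:9,13:15,16-triepoxylabdan-19,20-olide (C15 anomers) | CC(C)(C)[Si](C)(C)O[C@@H]1C[C@@]2(CO2)[C@]2(CC[C@]3(CC(O)OC3)O2)[C@]23CCC[C@](C)(C(=O)OC2)[C@@H]13 | intermediate
32 | 15-methanesulfonate of lactol 31 (C15 anomers) | CC(C)(C)[Si](C)(C)O[C@@H]1C[C@@]2(CO2)[C@]2(CC[C@]3(CC(OS(C)(=O)=O)OC3)O2)[C@]23CCC[C@](C)(C(=O)OC2)[C@@H]13 | intermediate (not isolated)
33 | (4S,5S,6R,8R,9S,10S,13R)-6-(tert-butyldimethylsilyloxy)-8,17:9,13:15,16-triepoxylabd-14-en-19,20-olide | CC(C)(C)[Si](C)(C)O[C@@H]1C[C@@]2(CO2)[C@]2(CC[C@]3(C=COC3)O2)[C@]23CCC[C@](C)(C(=O)OC2)[C@@H]13 | intermediate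
34 | (4S,5S,6R,8R,9S,10S,13R)-6-hydroxy-8,17:9,13:15,16-triepoxylabd-14-en-19,20-olide | O[C@@H]1C[C@@]2(CO2)[C@]2(CC[C@]3(C=COC3)O2)[C@]23CCC[C@](C)(C(=O)OC2)[C@@H]13 | intermediate
35 | (4S,5S,6R,8R,9S,10S,13R)-6-acetoxy-8,17:9,13:15,16-triepoxylabd-14-en-19,20-olide | CC(=O)O[C@@H]1C[C@@]2(CO2)[C@]2(CC[C@]3(C=COC3)O2)[C@]23CCC[C@](C)(C(=O)OC2)[C@@H]13 | target

**Step count**
Total: 23 steps. Longest linear sequence: 21 steps (steps 2–14 and 16–23, from 4).

**Three steps most likely to fail**

Step 8. The fused mode makes the electrophilic C5 bond to the substituted end of an unactivated 1,1-disubstituted alkene, which is polarity-mismatched. The cycloaddition may therefore be slow, leak into the bridged regiochemistry or lose exo selectivity while the alkylidene Meldrum's acid decomposes. The fallback makes the dienophile polarity-matched with a removable phenylthio group on C20. It sets out from 9: PhSCl (CH2Cl2, −78 °C) followed by DBU should give the vinyl sulfide, 2-[(3R)-3,4-bis(tert-butyldimethylsilyloxy)butyl]-2-[5-chloro-1-(phenylsulfanyl)pent-1-en-2-yl]-1,3-dioxolane F1. Buffered HF·pyridine should then give the primary alcohol F2, and Dess–Martin oxidation the aldehyde F3. In the same Knoevenagel/cycloaddition with 12, C10 is now the nucleophilic β-carbon of a vinyl sulfide and oxygen closes onto the thio-substituted carbon, which should give the 20-phenylsulfanyl cycloadduct F4 at lower temperature. Radical desulfurisation (Bu3SnH, AIBN, toluene, 80 °C) returns to 14.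

Step 18. Facial control at C13 is weak, and the retro-addition can hold part of the material as open butenolide, so the 13R spiro ether may not predominate. The fallback sets C13 by ligand control in a Tsuji–Trost etherification. It sets out from 26: NBS/NaHCO3 in acetone–H2O followed by NaBH4/CeCl3·7H2O should open the furan to the (Z)-enediol, the 15,16-dihydroxy-13(14)-ene F5. ClCO2Me/pyridine at −40 °C should acylate the less hindered C15 hydroxyl to give the 15-methyl carbonate F6. Pd2(dba)3·CHCl3 (zerovalent palladium) with an enantiopure DACH-phenyl bisphosphine ligand (the antipode that delivers 13R, fixed by one pilot run with each) ionises the carbonate. The C9 hydroxyl then attacks C13 of the allyl complex in the 5-exo mode to give the 13-vinyl-13-hydroxymethyl tetrahydrofuran F7. mCPBA should epoxidise the 1,1-disubstituted C8=C17 in preference to the vinyl group to give the epoxide F8. 9-BBN then NaBO3 should give the 15,16-diol F9, and TEMPO/PhI(OAc)2 oxidative lactonisation at the less hindered C15 returns to 30.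

Step 19. The peracid may attack the face syn to C1, or both faces, because the face anti to C1 is flanked by the axial C11 and the spiro ring. The fallback reverses which atom is delivered to the open face. It sets out from 29: ozonolysis (O3, CH2Cl2/MeOH, −78 °C; Me2S) should give the 8-oxo-17-nor ketone F10. Kinetic Corey–Chaykovsky methylenation (Me3S+ I−, KHMDS, THF, 0 °C) then brings in carbon on the face that the oxygen electrophile preferred, so oxygen ends on the opposite face, and this returns to 30.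

**Further compounds**
F1 | step 8 | 2-[(3R)-3,4-bis(tert-butyldimethylsilyloxy)butyl]-2-[5-chloro-1-(phenylsulfanyl)pent-1-en-2-yl]-1,3-dioxolane (E/Z mixture) | CC(C)(C)[Si](C)(C)OC[C@H](O[Si](C)(C)C(C)(C)C)CCC1(OCCO1)C(=CSc1ccccc1)CCCCl
F2 | step 8 | (2R)-2-(tert-butyldimethylsilyloxy)-4-{2-[5-chloro-1-(phenylsulfanyl)pent-1-en-2-yl]-1,3-dioxolan-2-yl}butan-1-ol | OC[C@H](O[Si](C)(C)C(C)(C)C)CCC1(OCCO1)C(=CSc1ccccc1)CCCCl
F3 | step 8 | (2R)-2-(tert-butyldimethylsilyloxy)-4-{2-[5-chloro-1-(phenylsulfanyl)pent-1-en-2-yl]-1,3-dioxolan-2-yl}butanal | O=C[C@H](O[Si](C)(C)C(C)(C)C)CCC1(OCCO1)C(=CSc1ccccc1)CCCCl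
F4 | step 8 | 20-phenylsulfanyl derivative of cycloadduct 14 (C20 epimers) | CC(C)(C)[Si](C)(C)O[C@@H]1CCC2(OCCO2)[C@]3(CCCCl)C(Sc2ccccc2)OC2=C(C(=O)OC(C)(C)O2)[C@@H]13
F5 | step 18 | (4S,5S,6R,9R,10S,13Z)-6-(tert-butyldimethylsilyloxy)-9,15,16-trihydroxylabda-8(17),13-dien-19,20-olide | CC(C)(C)[Si](C)(C)O[C@@H]1CC(=C)[C@](O)(CC/C(CO)=C/CO)[C@]23CCC[C@](C)(C(=O)OC2)[C@@H]13
F6 | step 18 | 15-O-methoxycarbonyl derivative of F5 | CC(C)(C)[Si](C)(C)O[C@@H]1CC(=C)[C@](O)(CC/C(CO)=C/COC(=O)OC)[C@]23CCC[C@](C)(C(=O)OC2)[C@@H]13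
F7 | step 18 | (13R)-6-(tert-butyldimethylsilyloxy)-9,13-epoxy-16-hydroxylabda-8(17),14-dien-19,20-olide | CC(C)(C)[Si](C)(C)O[C@@H]1CC(=C)[C@]2(CC[C@@](C=C)(CO)O2)[C@]23CCC[C@](C)(C(=O)OC2)[C@@H]13
F8 | step 18 | (8R,13R)-6-(tert-butyldimethylsilyloxy)-8,17:9,13-diepoxy-16-hydroxylabd-14-en-19,20-olide | CC(C)(C)[Si](C)(C)O[C@@H]1C[C@@]2(CO2)[C@]2(CC[C@@](C=C)(CO)O2)[C@]23CCC[C@](C)(C(=O)OC2)[C@@H]13
F9 | step 18 | (8R,13R)-6-(tert-butyldimethylsilyloxy)-8,17:9,13-diepoxy-15,16-dihydroxylabdan-19,20-olide | CC(C)(C)[Si](C)(C)O[C@@H]1C[C@@]2(CO2)[C@]2(CC[C@@](CCO)(CO)O2)[C@]23CCC[C@](C)(C(=O)OC2)[C@@H]13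
F10 | step 19 | (13R)-6-(tert-butyldimethylsilyloxy)-9,13-epoxy-8-oxo-17-norlabdane-15,16:19,20-diolide | CC(C)(C)[Si](C)(C)O[C@@H]1CC(=O)[C@]2(CC[C@]3(CC(=O)OC3)O2)[C@]23CCC[C@](C)(C(=O)OC2)[C@@H]13
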